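**Plan**
- Target in labdane numbering: trans-decalin with 2-OAc, gem-dimethyl C4, C7=C8 and the C9 side chain C11–C15–OAc; configuration 2R,5R,9R,10R,13S.
- Cuts, in retrosynthetic order: the acetates; C9–C11; C7–C8 (Claisen) and C8–C9 (ethyl ketone); the two C4 methyl groups and C3–C4 (aldol); then C2 is rejoined to C7 and C1–C10 and C5–C6 are cut as a [4+2].
- Enabling feature: the vicinal ring-fusion carbons C10 and C5 carry C1 and C6, whose neighbours C2 (oxygenated) and C7 (olefinic) are 1,6-related. Joining C2 to C7 gives a cyclohexene (C10, C1, C2, C7, C6, C5) that divides into a diene C1–C2–C7–C6 and the cis olefin C10=C5 of a butenolide C9–C10–C5–C4.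
- Forward: temporary Diels–Alder ring, ozonolysis, ring A (C3–C4 aldol, two cuprate methylations), ring B (C8 to C7 Claisen), side chain at C9, C7=C8 through a reductively formed enol triflate, C2 reduction, acetylation.
- Stereochemistry: the menthol-resolved acetal carbon C4 steers the diene anti and fixes C10 and C5; C9 comes from axial protonation in the Li/NH3 enone reduction; C2 from a thermodynamic dissolving-metal reduction; C13 from the R half ester of 3-methylglutaric acid.

Key step: step 4

Remark: labdane numbering is used for all intermediates (C17 on C8, C18 and C19 on C4, C20 on C10).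
Remark: the R monomethyl ester of 3-methylglutaric acid (21) is taken as purchasable; it is the desymmetrised methanolysis product of 3-methylglutaric anhydride.

Step 1
Reactants: 1 citraconic anhydride
Product: 2 5-hydroxy-3-methylfuran-2(5H)-one (racemic lactol)
Conditions: LiAlH(OtBu)3 (1.05 equiv), THF, −40 to −10 °C; 1 M HCl
Reagents that add atoms: none
Why: Partial hydride reduction of an unsymmetrical cyclic anhydride: the bulky alkoxyaluminium hydride should attack the less hindered carbonyl (the one on the CH carbon) and stop at the aldehyde oxidation level, which closes to the lactol on acidification, so that the methyl group sits next to the surviving lactone carbonyl and the new acetal centre is racemic.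

Step 2
Reactants: 2 5-hydroxy-3-methylfuran-2(5H)-one; 3 (−)-menthol
Product: 4 (5S)-5-[(1R,2S,5R)-menthyloxy]-3-methylfuran-2(5H)-one
Conditions: TsOH·H2O (cat.), PhMe, reflux, azeotropic removal of water; separation of the acetal epimers by crystallisation or chromatography
Reagents that add atoms: none
Why: Acid-catalysed acetalisation of the lactol through its acyloxy-oxocarbenium ion should give both acetal epimers, which are diastereomers because of the menthyl group and therefore separable; the 5S epimer is kept and the other is put back under the same acid, where the acetal centre equilibrates.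

Step 3
Reactants: 5 3-methylbut-3-en-2-one
Product: 6 2-(tert-butyldimethylsilyloxy)-3-methylbuta-1,3-diene
Conditions: TBSOTf, Et3N, Et2O, 0 °C
Reagents that add atoms: tert-butyldimethylsilyl trifluoromethanesulfonate CC(C)(C)[Si](C)(C)OS(=O)(=O)C(F)(F)F
Why: Silyl enol ether formation by soft enolisation: the ketone can enolise only towards its acetyl methyl group, so O-silylation gives the cross-conjugated 2-siloxydiene as a single isomer.

Step 4
Reactants: 4 (5S)-5-menthyloxy-3-methylfuran-2(5H)-one; 6 2-(tert-butyldimethylsilyloxy)-3-methylbuta-1,3-diene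
Product: 7 cis-fused cyclohexene–butyrolactone adduct (silyl enol ether C7=C2, menthyl acetal at C4)
Conditions: 6 (3 equiv), BHT (cat.), PhMe, sealed tube, 160 °C
Reagents that add atoms: none
Why: Concerted, asynchronous [4+2] cycloaddition of normal electron demand, in which the diene terminus next to the siloxy carbon (C6, largest HOMO coefficient) bonds first to the electrophilic beta carbon C5 of the butenolide while C1 closes onto the alpha carbon C10. The closest known reaction type is the thermal Diels–Alder addition of 2-silyloxybuta-1,3-dienes to 5-alkoxyfuran-2(5H)-ones. The cyclohexene ring (C10, C1, C2, C7, C6, C5) closes by suprafacial addition to both partners; it is temporary and is cut between C2 and C7 in step 5. C10 and C5 are formed together, their cis relationship being fixed by the lactone-locked Z olefin and their absolute sense by the acetal stereocentre C4, since the diene adds to the face anti to the menthyloxy group. The step needs regioselectivity, secured by the siloxy donor outweighing the methyl group, and facial selectivity, secured by the acetal substituent, while endo or exo orientation has no stereochemical consequence because both diene termini are unsubstituted. The alpha-methyl group makes the dienophile sluggish, hence the excess of diene, the radical inhibitor and the high temperature.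

Step 5
Reactants: 7 Diels–Alder adduct
Product: 9 methyl ester of the ring-opened keto acid (C2 methyl ketone; C7 methyl ester; lactone acetal intact), via keto acid 8 (not isolated)
Conditions: O3, CH2Cl2/MeOH, −78 °C; Me2S, −78 °C to rt; then MeI, K2CO3, DMF, rt
Reagents that add atoms: ozone [O-][O+]=O; iodomethane CI
Why: Ozonolysis of a silyl enol ether followed by SN2 esterification: the electron-rich tetrasubstituted enol ether is the only C=C bond of 7, its cleavage between C2 and C7 should leave a methyl ketone at C2 and a silyl ester at C7 that hydrolyses on work-up, and methylation of the free acid marks C7 as an ester while the C9 carboxyl stays masked in the lactone acetal; no stereocentre is touched.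

Step 6
Reactants: 9 keto ester lactone acetal
Product: 11 ring-A cyclohexenone acid (C2 ketone; C3=C4; C9 acid on C10; CH2CO2Me on C5), via hydroxylactone 10 (not isolated)
Conditions: TFA/H2O (9:1), rt; evaporate; then TsOH·H2O (cat.), PhMe, reflux, azeotropic removal of water
Reagents that add atoms: water O (it supplies the hydroxyl oxygen of 10, which leaves again in the dehydration)
Why: Acetal hydrolysis followed by an intramolecular aldol condensation, 6-(enolendo)-exo-trig: aqueous acid releases menthol and the C4 aldehyde as its lactol 10, and under acid catalysis the acetyl methyl carbon C3, the only enolisable carbon that can reach C4 through a six-membered ring, adds and dehydrates to the ring-A cyclohexenone with the C9 acid set free; C5 and C10 are carried through unchanged.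

Step 7
Reactants: 11 cyclohexenone acid
Product: 12 4-methyl keto acid (both C4 epimers)
Conditions: Me2CuLi (3.5 equiv), Et2O, −78 to 0 °C; aq. NH4Cl
Reagents that add atoms: lithium dimethylcuprate [Li+].C[Cu-]C
Why: Conjugate addition of a lithium dialkylcuprate to the enone (the first equivalent is spent on the carboxylic acid) should place the first methyl group on C4; the configuration of this new centre does not matter because C4 becomes sp2 again in step 8.

Step 8
Reactants: 12 4-methyl keto acid
Product: 13 4-methyl cyclohexenone acid (C3=C4)
Conditions: IBX, DMSO/PhMe, 70 °C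
Reagents that add atoms: none
Why: Ketone-to-enone dehydrogenation with the hypervalent iodine oxidant IBX: because C10 is quaternary the ketone can desaturate only between C3 and C4, so the 4-methyl enone should be the single regioisomer.

Step 9
Reactants: 13 4-methyl cyclohexenone acid
Product: 15 4,4-dimethyl keto acid, via bis(trimethylsilyl) derivative 14 (not isolated)
Conditions: Me2CuLi (4 equiv), TMSCl, THF/Et2O, −78 to −20 °C; 1 M HCl
Reagents that add atoms: lithium dimethylcuprate [Li+].C[Cu-]C; chlorotrimethylsilane C[Si](C)(C)Cl (silicon is carried only by 14)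
Why: Chlorosilane-accelerated conjugate addition of the cuprate to the beta,beta-disubstituted enone should build quaternary C4 with its two methyl groups (C18 and C19), the enolate being held as silyl enol ether 14 until the acidic work-up; C4 is not a stereocentre.

Step 10
Reactants: 15 4,4-dimethyl keto acid
Product: 16 C2 ethylene ketal acid
Conditions: TMSOCH2CH2OTMS, TMSOTf (cat.), CH2Cl2, −78 to −20 °C; aqueous work-up at pH 4
Reagents that add atoms: 1,2-bis(trimethylsilyloxy)ethane C[Si](C)(C)OCCO[Si](C)(C)C
Why: Ketalisation of the C2 ketone under aprotic silyl triflate catalysis, driven by formation of hexamethyldisiloxane, should mask C2 for the basic and organometallic steps ahead without touching the methyl ester or the hindered acid, whose transient silyl ester falls off on work-up.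

Step 11
Reactants: 16 ketal acid
Product: 18 C9 ethyl ketone (C7 methyl ester, C2 ketal), via acid chloride 17 (not isolated)
Conditions: 1-chloro-N,N,2-trimethylprop-1-en-1-amine, CH2Cl2, 0 °C to rt; then Et2CuLi, Et2O, −78 °C
Reagents that add atoms: 1-chloro-N,N,2-trimethylprop-1-en-1-amine CC(C)=C(Cl)N(C)C (chlorine is carried only by 17); lithium diethylcuprate [Li+].CC[Cu-]CC
Why: Ketone synthesis from an acid chloride and a lithium dialkylcuprate: the neutral chloroenamine converts the hindered C9 acid into its chloride without harming the ketal, and the cuprate should deliver one ethyl group (C8 and C17) and stop at the ketone, leaving the C7 ester alone.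

Step 12
Reactants: 18 ethyl ketone ester
Product: 19 trans-decalin-7,9-dione (2-methyl-1,3-dione in ring B, C2 ketal)
Conditions: KOtBu, THF, 0 °C to rt; dilute HCl to pH 4–5 at 0 °C
Reagents that add atoms: none
Why: Intramolecular Claisen (Dieckmann-type) condensation, 6-(enolendo)-exo-trig: C8 is the only enolisable carbon of the ketone, its enolate should attack the C7 ester and the equilibrium is pulled over by deprotonation of the resulting 2-methyl-1,3-dione, and since the C9 and C6 arms are trans on ring A the new ring B is trans-fused.

Step 13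
Reactants: 19 decalin-7,9-dione
Product: 20 7-isobutoxy-8-methyl-dec-7-en-9-one (vinylogous ester, C2 ketal)
Conditions: isobutanol, TsOH·H2O (cat.), PhH, reflux, azeotropic removal of water
Reagents that add atoms: 2-methylpropan-1-ol CC(C)CO
Why: Vinylogous ester formation by acid-catalysed enol etherification under equilibrating conditions should place the alkoxy group on the less hindered carbonyl carbon C7 and leave C9, next to quaternary C10, as the carbonyl group.

Step 14
Reactants: 21 (3R)-5-methoxy-3-methyl-5-oxopentanoic acid
Product: 22 methyl (3R)-5-hydroxy-3-methylpentanoate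
Conditions: BH3·SMe2, THF, 0 °C to rt; MeOH
Reagents that add atoms: none
Why: Chemoselective borane reduction of a carboxylic acid beside a methyl ester should turn the acid terminus into the future C15 carbinol; the C13 stereocentre comes with the starting material and is not involved.

Step 15
Reactants: 22 methyl (3R)-5-hydroxy-3-methylpentanoate
Product: 23 methyl (3R)-5-(tert-butyldimethylsilyloxy)-3-methylpentanoate
Conditions: TBSCl, imidazole, DMF, 0 °C to rt
Reagents that add atoms: tert-butyldimethylsilyl chloride CC(C)(C)[Si](C)(C)Cl
Why: Silyl ether formation, done at once on the crude hydroxy ester to forestall lactonisation, protects the C15 hydroxyl for the organolithium and dissolving-metal steps.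

Step 16
Reactants: 23 silyloxy ester
Product: 24 (3S)-5-(tert-butyldimethylsilyloxy)-3-methylpentan-1-ol
Conditions: LiAlH4, THF, 0 °C
Reagents that add atoms: none
Why: Hydride reduction of the ester to the primary alcohol provides the C11 terminus.

Step 17
Reactants: 24 silyloxy alcohol
Product: 25 tert-butyl{[(3R)-5-iodo-3-methylpentyl]oxy}dimethylsilane
Conditions: I2, PPh3, imidazole, CH2Cl2, 0 °C to rt
Reagents that add atoms: iodine II
Why: Appel-type iodination (SN2 displacement of the alkoxyphosphonium ion by iodide) gives the primary iodide needed for halogen–lithium exchange.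

Step 18
Reactants: 25 side-chain iodide; 20 vinylogous ester
Product: 28 C8=C9 enone with C7 carbonyl and the full side chain on C9, via organolithium 26 (not isolated), via tertiary allylic alcohol 27 (not isolated)
Conditions: 25, t-BuLi (2 equiv), Et2O/pentane, −78 °C; add 20 in THF, −78 to 0 °C; then 0.5 M HCl, THF, 0 °C
Reagents that add atoms: tert-butyllithium [Li]C(C)(C)C (lithium is carried only by 26); water O
Why: Stork–Danheiser sequence: iodine–lithium exchange, 1,2-addition of the primary alkyllithium to the C9 carbonyl of the vinylogous ester from the face anti to the C10 methyl group and mild acid hydrolysis with allylic transposition should form the C9–C11 bond and give the C8=C9 enone with its carbonyl at C7; the carbinol centre of 27 is lost again and C13 is carried in intact.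

Step 19
Reactants: 28 enone
Product: 30 C7 enol triflate (C7=C8, H9 trans to the C10 methyl group), via lithium enolate 29 (not isolated)
Conditions: Li (2.2 equiv), t-BuOH (1 equiv), liquid NH3/THF, −78 °C; isoprene; evaporate NH3; PhNTf2, THF, 0 °C to rt
Reagents that add atoms: lithium [Li] (carried only by 29); N-phenylbis(trifluoromethanesulfonimide) O=S(=O)(N(c1ccccc1)S(=O)(=O)C(F)(F)F)C(F)(F)F
Why: Birch-type dissolving-metal reduction of the enone followed by enolate O-triflation: the beta carbon C9 should be protonated on the face anti to the axial C10 methyl group, which makes H9 axial and the side chain equatorial (the more stable arrangement, the 9R centre of the target), and the regiodefined C7–C8 enolate is caught as its triflate before it can equilibrate.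

Step 20
Reactants: 30 enol triflate
Product: 31 labd-7-ene with C2 ketal and C15 silyl ether
Conditions: Pd(OAc)2 (cat.), PPh3, Bu3N, HCO2H, DMF, 60 °C
Reagents that add atoms: none
Why: Palladium-catalysed formate reduction of an enol triflate (oxidative addition, formate exchange, loss of carbon dioxide, reductive elimination) should replace the triflate by hydrogen and leave the double bond fixed between C7 and C8.

Step 21
Reactants: 31 protected labd-7-ene
Product: 32 15-hydroxylabd-7-en-2-one
Conditions: 1 M HCl, THF, rt
Reagents that add atoms: water O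
Why: Acid hydrolysis should remove the strained C2 ketal and the silyl ether in one operation, dilute acid at room temperature leaving the isolated trisubstituted alkene in place.

Step 22
Reactants: 32 keto alcohol
Product: 33 (2R)-labd-7-ene-2,15-diol
Conditions: Li, liquid NH3/THF, MeOH, −78 °C; NH4Cl
Reagents that add atoms: none
Why: Dissolving-metal reduction of the ketone should give the thermodynamically preferred equatorial alcohol (2R, trans to the C10 methyl group), because an axial oxygen at C2 would be syn-diaxial to the methyl groups on C4 and C10, whereas hydride reagents would enter from the open equatorial side and give the axial epimer; the isolated alkene is inert.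

Step 23
Reactants: 33 diol
Product: 34 target diacetate CNP0220683.1
Conditions: Ac2O, pyridine, DMAP (cat.), rt
Reagents that add atoms: acetic anhydride CC(=O)OC(C)=O
Why: Acylation of the primary and the secondary hydroxyl group with retention at C2 gives the diacetate.

**Compound list**
1 | citraconic anhydride (3-methylfuran-2,5-dione) | CC1=CC(=O)OC1=O | starting material
2 | 5-hydroxy-3-methylfuran-2(5H)-one, racemic | CC1=CC(O)OC1=O | intermediate
3 | (−)-menthol, (1R,2S,5R)-5-methyl-2-(propan-2-yl)cyclohexan-1-ol | CC(C)[C@@H]1CC[C@@H](C)C[C@H]1O | starting material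
4 | (5S)-5-[(1R,2S,5R)-menthyloxy]-3-methylfuran-2(5H)-one | CC1=C[C@@H](O[C@@H]2C[C@H](C)CC[C@H]2C(C)C)OC1=O | intermediate
5 | 3-methylbut-3-en-2-one | CC(=C)C(C)=O | starting material
6 | 2-(tert-butyldimethylsilyloxy)-3-methylbuta-1,3-diene | C=C(C)C(=C)O[Si](C)(C)C(C)(C)C | intermediate
7 | (3S,3aS,7aR)-5-(tert-butyldimethylsilyloxy)-3-[(1R,2S,5R)-menthyloxy]-6,7a-dimethyl-3a,4,7,7a-tetrahydro-2-benzofuran-1(3H)-one; cis-fused, menthyloxy anti to the cyclohexene ring | C[C@@]12CC(C)=C(O[Si](C)(C)C(C)(C)C)C[C@@H]1[C@@H](O[C@@H]3C[C@H](C)CC[C@H]3C(C)C)OC2=O | intermediate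
8 | 2-[(2S,3S,4R)-2-[(1R,2S,5R)-menthyloxy]-4-methyl-5-oxo-4-(2-oxopropyl)oxolan-3-yl]acetic acid | C[C@@]1(CC(C)=O)[C@H](CC(=O)O)[C@@H](O[C@@H]2C[C@H](C)CC[C@H]2C(C)C)OC1=O | intermediate (not isolated)
9 | methyl 2-[(2S,3S,4R)-2-[(1R,2S,5R)-menthyloxy]-4-methyl-5-oxo-4-(2-oxopropyl)oxolan-3-yl]acetate | C[C@@]1(CC(C)=O)[C@H](CC(=O)OC)[C@@H](O[C@@H]2C[C@H](C)CC[C@H]2C(C)C)OC1=O | intermediate
10 | methyl 2-[(3S,4R)-2-hydroxy-4-methyl-5-oxo-4-(2-oxopropyl)oxolan-3-yl]acetate, both lactol epimers | C[C@@]1(CC(C)=O)[C@H](CC(=O)OC)C(O)OC1=O | intermediate (not isolated)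
11 | (1R,6R)-6-(2-methoxy-2-oxoethyl)-1-methyl-3-oxocyclohex-4-ene-1-carboxylic acid (carboxyl trans to the ester arm) | C[C@@]1(C(=O)O)CC(=O)C=C[C@H]1CC(=O)OC | intermediate
12 | (1R,6R)-6-(2-methoxy-2-oxoethyl)-1,5-dimethyl-3-oxocyclohexane-1-carboxylic acid, both C5 (labdane C4) epimers | C[C@@]1(C(=O)O)CC(=O)CC(C)[C@H]1CC(=O)OC | intermediate
13 | (1R,6R)-6-(2-methoxy-2-oxoethyl)-1,5-dimethyl-3-oxocyclohex-4-ene-1-carboxylic acid | C[C@@]1(C(=O)O)CC(=O)C=C(C)[C@H]1CC(=O)OC | intermediate
14 | trimethylsilyl (1R,6R)-6-(2-methoxy-2-oxoethyl)-1,5,5-trimethyl-3-(trimethylsilyloxy)cyclohex-3-ene-1-carboxylate | C[C@@]1(C(=O)O[Si](C)(C)C)CC(O[Si](C)(C)C)=CC(C)(C)[C@H]1CC(=O)OC | intermediate (not isolated)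
15 | (1R,6R)-6-(2-methoxy-2-oxoethyl)-1,5,5-trimethyl-3-oxocyclohexane-1-carboxylic acid | C[C@@]1(C(=O)O)CC(=O)CC(C)(C)[C@H]1CC(=O)OC | intermediate
16 | (7R,8R)-8-(2-methoxy-2-oxoethyl)-7,9,9-trimethyl-1,4-dioxaspiro[4.5]decane-7-carboxylic acid | C[C@@]1(C(=O)O)CC2(OCCO2)CC(C)(C)[C@H]1CC(=O)OC | intermediate
17 | acid chloride of 16 | C[C@@]1(C(Cl)=O)CC2(OCCO2)CC(C)(C)[C@H]1CC(=O)OC | intermediate (not isolated)
18 | methyl 2-[(7R,8R)-7,9,9-trimethyl-7-propanoyl-1,4-dioxaspiro[4.5]decan-8-yl]acetate | C[C@@]1(C(=O)CC)CC2(OCCO2)CC(C)(C)[C@H]1CC(=O)OC | intermediate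
19 | (5R,10R)-2,2-ethylenedioxy-4,4,8,10-tetramethyl-trans-decalin-7,9-dione (labdane numbering; H5 and the C10 methyl trans; C8 epimers, enolisable) | C[C@@]12CC3(OCCO3)CC(C)(C)[C@H]1CC(=O)C(C)C2=O | intermediate
20 | (5R,10R)-2,2-ethylenedioxy-7-isobutoxy-4,4,8,10-tetramethyl-trans-dec-7-en-9-one (labdane numbering) | C[C@@]12CC3(OCCO3)CC(C)(C)[C@H]1CC(OCC(C)C)=C(C)C2=O | intermediate
21 | (3R)-5-methoxy-3-methyl-5-oxopentanoic acid (R monomethyl 3-methylglutarate) | OC(=O)C[C@@H](C)CC(=O)OC | starting material
22 | methyl (3R)-5-hydroxy-3-methylpentanoate | OCC[C@@H](C)CC(=O)OC | intermediate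
23 | methyl (3R)-5-(tert-butyldimethylsilyloxy)-3-methylpentanoate | CC(C)(C)[Si](C)(C)OCC[C@@H](C)CC(=O)OC | intermediate
24 | (3S)-5-(tert-butyldimethylsilyloxy)-3-methylpentan-1-ol | CC(C)(C)[Si](C)(C)OCC[C@@H](C)CCO | intermediate
25 | tert-butyl{[(3R)-5-iodo-3-methylpentyl]oxy}dimethylsilane | CC(C)(C)[Si](C)(C)OCC[C@@H](C)CCI | intermediate
26 | [(3S)-5-(tert-butyldimethylsilyloxy)-3-methylpentyl]lithium | CC(C)(C)[Si](C)(C)OCC[C@@H](C)CC[Li] | intermediate (not isolated)
27 | 1,2-adduct: 9-hydroxy-7-isobutoxy-dec-7-ene carrying the C11–C15 chain on C9 (C2 ketal, C15 silyl ether; C9 epimers) | C[C@@]12CC3(OCCO3)CC(C)(C)[C@H]1CC(OCC(C)C)=C(C)C2(O)CC[C@H](C)CCO[Si](C)(C)C(C)(C)C | intermediate (not isolated)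
28 | (5R,10R,13S)-15-(tert-butyldimethylsilyloxy)-2,2-ethylenedioxylabd-8-en-7-one | C[C@@]12CC3(OCCO3)CC(C)(C)[C@H]1CC(=O)C(C)=C2CC[C@H](C)CCO[Si](C)(C)C(C)(C)C | intermediate
29 | lithium C7 enolate of the 8,9-reduced ketone (C7=C8; H9 trans to the C10 methyl group) | C[C@@]12CC3(OCCO3)CC(C)(C)[C@H]1CC(O[Li])=C(C)[C@H]2CC[C@H](C)CCO[Si](C)(C)C(C)(C)C | intermediate (not isolated)
30 | 15-(tert-butyldimethylsilyloxy)-2,2-ethylenedioxylabd-7-en-7-yl trifluoromethanesulfonate (H5 and H9 on one face, C10 methyl and side chain on the other) | C[C@@]12CC3(OCCO3)CC(C)(C)[C@H]1CC(OS(=O)(=O)C(F)(F)F)=C(C)[C@H]2CC[C@H](C)CCO[Si](C)(C)C(C)(C)C | intermediate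
31 | (5R,9R,10R,13S)-15-(tert-butyldimethylsilyloxy)-2,2-ethylenedioxylabd-7-ene | C[C@@]12CC3(OCCO3)CC(C)(C)[C@H]1CC=C(C)[C@H]2CC[C@H](C)CCO[Si](C)(C)C(C)(C)C | intermediate
32 | (5R,9R,10R,13S)-15-hydroxylabd-7-en-2-one | C[C@@]12CC(=O)CC(C)(C)[C@H]1CC=C(C)[C@H]2CC[C@H](C)CCO | intermediate
33 | (2R,5R,9R,10R,13S)-labd-7-ene-2,15-diol | C[C@@]12C[C@H](O)CC(C)(C)[C@H]1CC=C(C)[C@H]2CC[C@H](C)CCO | intermediate
34 | (2R,5R,9R,10R,13S)-labd-7-ene-2,15-diyl diacetate (CNP0220683.1) | CC(=O)OCC[C@@H](C)CC[C@@H]1C(C)=CC[C@@H]2C(C)(C)C[C@@H](OC(C)=O)C[C@@]12C | target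

Total step count: 23.
Longest linear sequence: 18 steps (steps 1, 2, 4–13 and 18–23); step 3 and steps 14–17 are side branches.

**Steps most likely to fail**

Step 4. The alpha-methyl group retards the dienophile, so at the temperature required the diene may polymerise or lose its silyl group before it adds, and its methyl group may erode the regiocontrol of the siloxy group. The fallback makes the same two bonds stepwise by an anionic double Michael addition and sets out from 4 and 5. Ketone 5 is deprotonated at its acetyl methyl group (LDA, THF, −78 °C) to lithium 3-methylbuta-1,3-dien-2-olate F1. Its CH2 terminus adds to C5 of 4 anti to the menthyloxy group. The lactone enolate so formed closes onto the isopropenyl ketone (C10 to C1) to give the bicyclic lithium enolate F2 (C7=C2). F2 is silylated in the same flask (TBSCl, DMPU), which returns to the route at 7.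

Step 6. Enolisation of the unmasked C4 aldehyde towards C5 under the acidic conditions would epimerise C5 and scramble the C5/C10 relationship set in step 4. The fallback never frees the aldehyde and sets out from 9. Kinetic enolisation at the acetyl methyl group (LDA, TMSCl, THF, −78 °C) gives the trimethylsilyl enol ether F3. A silyl triflate (TMSOTf, CH2Cl2, −78 °C) then ionises the menthyloxy acetal to the acyloxy-oxocarbenium ion, which the enol ether attacks intramolecularly (Mukaiyama-type addition to an acetal) to give the bridged keto lactone F4. DBU (THF, rt, then acidification) opens this beta-acyloxy ketone by E1cB elimination, which returns to the route at 11.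

Step 9. Conjugate addition to the hindered beta,beta-disubstituted enone next to C5 may stall, with gamma-deprotonation or 1,2-addition taking over. The fallback replaces the second cuprate addition by cyclopropanation and reductive ring opening and sets out from 13. Corey–Chaykovsky cyclopropanation (Me3S(O)I, NaH, DMSO) across C3–C4 gives the cyclopropyl ketone F5. SmI2 (THF/DMPU, t-BuOH) then cleaves the cyclopropane bond between C3 and the added CH2 carbon, which overlaps with the ketyl, so that this carbon becomes the second methyl group on C4. This returns to the route at 15.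

**Further compounds**
F1 | step 4 | lithium 3-methylbuta-1,3-dien-2-olate | C=C(C)C(=C)O[Li]
F2 | step 4 | bicyclic lithium enolate (lithium analogue of 7) | C[C@@]12CC(C)=C(O[Li])C[C@@H]1[C@@H](O[C@@H]3C[C@H](C)CC[C@H]3C(C)C)OC2=O
F3 | step 6 | trimethylsilyl enol ether of 9 (C2=C3) | C[C@@]1(CC(=C)O[Si](C)(C)C)[C@H](CC(=O)OC)[C@@H](O[C@@H]2C[C@H](C)CC[C@H]2C(C)C)OC1=O
F4 | step 6 | bridged keto lactone (C4–O–C9 lactone across ring A, C2 ketone) | C[C@]12CC(=O)C[C@H](OC1=O)[C@H]2CC(=O)OC
F5 | step 9 | cyclopropyl ketone from 13 (CH2 bridging C3 and C4) | C[C@@]1(C(=O)O)CC(=O)C2CC2(C)[C@H]1CC(=O)OC
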